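**Retrosynthetic overview**
1. The C4–aryl bond is cut last: the ring A quinone methide of a 2,3-trans flavan-3,4-diol is attacked by C2 of piceatannol, anti to the C3–OH, which sets C4.
2. The flavan-3,4-diol comes from a 2,3-trans 3-benzoyloxyflavanone by one hydride step that reduces C4=O and removes all esters.
3. The C3–O bond is made by a [3,3]-sigmatropic rearrangement of the N-benzoyloxy enamine of the flavanone, trans to the C2 aryl, which sets C3.
4. C2 and the whole chroman (rings A, B, C) are bought as (S)-liquiritigenin; rings D and E are bought as piceatannol.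
5. No ring is built in the route; the order of events is protection, C3–O, reduction, C4–C.

Assumption: (S)-liquiritigenin (the licorice flavanone) is bought as the natural 2S enantiomer of high ee, and piceatannol as the E isomer.

**Step 1**
Reactants: 1 (S)-liquiritigenin
Product: 2 (2S)-7-acetoxy-2-(4-acetoxyphenyl)chroman-4-one
Conditions: Ac2O (3 equiv), pyridine, 0 °C → rt, 2 h
Reagents that add atoms: acetic anhydride CC(=O)OC(C)=O
Why: O-acetylation of both phenols under weakly basic conditions leaves the flavanone ring closed (C2 untouched) and makes the C4 carbonyl less electron-rich for the condensation in step 2.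

**Step 2**
Reactants: 2 (2S)-7-acetoxy-2-(4-acetoxyphenyl)chroman-4-one
Product: 5 (2R,3R)-7-acetoxy-2-(4-acetoxyphenyl)-4-oxochroman-3-yl benzoate (2,3-trans), via N-benzoyloxy enamine 3 (not isolated), via benzoyloxy imine 4 (not isolated)
Conditions: MeNH(OBz)·HCl (1.5 equiv), DMSO, 40 °C, 24 h; aqueous work-up
Reagents that add atoms: N-methyl-O-benzoylhydroxylamine hydrochloride CNOC(=O)c1ccccc1.Cl; water O (returns the C4 carbonyl oxygen on imine hydrolysis)
Why: Condensation gives the N-benzoyloxy enamine, whose concerted [3,3]-sigmatropic rearrangement (Tomkinson α-oxybenzoylation) forms the C3–O bond on the face away from the C2 aryl, any cis isomer equilibrating through the imine/enamine to the diequatorial 2,3-trans ester, all without base that could open the flavanone.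

**Step 3**
Reactants: 5 (2R,3R)-7-acetoxy-2-(4-acetoxyphenyl)-4-oxochroman-3-yl benzoate
Product: 6 (2R,3S,4R)-2-(4-hydroxyphenyl)chromane-3,4,7-triol (leucoguibourtinidin; 2,3-trans-3,4-trans)
Conditions: LiAlH4 (4 equiv), THF, −20 → 0 °C; EtOAc, then aq NH4Cl (pH ≈ 6)
Reagents that add atoms: none
Why: LiAlH4 reduction converts the ketone to the mainly all-equatorial 3,4-trans alcohol and cleaves the benzoate and both aryl acetates in the same operation, C2 and C3 being untouched and the C4 configuration being erased in step 4 anyway.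

**Step 4**
Reactants: 6 (2R,3S,4R)-2-(4-hydroxyphenyl)chromane-3,4,7-triol; 7 piceatannol
Product: 9 (2R,3S,4S)-4-{2-[(E)-2-(3,4-dihydroxyphenyl)ethenyl]-4,6-dihydroxyphenyl}-2-(4-hydroxyphenyl)chromane-3,7-diol (CNP0170061.1), via quinone methide 8 (not isolated)
Conditions: 7 (4 equiv), 0.1 M HCl in H2O–EtOH (3:1), rt, Ar, dark, 18 h
Reagents that add atoms: none
Why: Acid ionises the C4–OH (assisted by the para 7-OH) to the ring A quinone methide/benzylic cation, and Friedel–Crafts attack by C2 of the piceatannol resorcinol ring (ortho to one OH, para to the other) comes anti to the C3–OH on the 2,3-trans half-chair, giving the 3,4-trans (4S) centre as in the known biomimetic flavan-3,4-diol/stilbene condensation.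

**Compound list**
1 | (S)-liquiritigenin, (2S)-7-hydroxy-2-(4-hydroxyphenyl)chroman-4-one | O=C1C[C@@H](c2ccc(O)cc2)Oc2cc(O)ccc12 | starting material
2 | (2S)-7-acetoxy-2-(4-acetoxyphenyl)chroman-4-one | O=C1C[C@@H](c2ccc(OC(C)=O)cc2)Oc2cc(OC(C)=O)ccc12 | intermediate
3 | (2S)-7-acetoxy-2-(4-acetoxyphenyl)-4-[(benzoyloxy)(methyl)amino]-2H-chromene | CN(OC(=O)c1ccccc1)C1=C[C@@H](c2ccc(OC(C)=O)cc2)Oc2cc(OC(C)=O)ccc12 | intermediate
4 | (2R,3S)-7-acetoxy-2-(4-acetoxyphenyl)-4-(methylimino)chroman-3-yl benzoate (2,3-trans) | CN=C1[C@H](OC(=O)c2ccccc2)[C@@H](c2ccc(OC(C)=O)cc2)Oc2cc(OC(C)=O)ccc12 | intermediate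
5 | (2R,3R)-7-acetoxy-2-(4-acetoxyphenyl)-4-oxochroman-3-yl benzoate (2,3-trans) | O=C1[C@H](OC(=O)c2ccccc2)[C@@H](c2ccc(OC(C)=O)cc2)Oc2cc(OC(C)=O)ccc12 | intermediate
6 | (2R,3S,4R)-2-(4-hydroxyphenyl)chromane-3,4,7-triol (leucoguibourtinidin) | O[C@H]1[C@H](O)[C@@H](c2ccc(O)cc2)Oc2cc(O)ccc12 | intermediate
7 | piceatannol, 4-[(E)-2-(3,5-dihydroxyphenyl)ethenyl]benzene-1,2-diol | Oc1cc(O)cc(/C=C/c2ccc(O)c(O)c2)c1 | starting material
8 | (2R,3S)-3-hydroxy-2-(4-hydroxyphenyl)-2,3-dihydro-7H-chromen-7-one (ring A para-quinone methide) | O=C1C=CC2=C[C@H](O)[C@@H](c3ccc(O)cc3)OC2=C1 | intermediate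
9 | (2R,3S,4S)-4-{2-[(E)-2-(3,4-dihydroxyphenyl)ethenyl]-4,6-dihydroxyphenyl}-2-(4-hydroxyphenyl)chromane-3,7-diol | Oc1ccc([C@H]2Oc3cc(O)ccc3[C@@H](c3c(O)cc(O)cc3/C=C/c3ccc(O)c(O)c3)[C@@H]2O)cc1 | target

**Totals**
Total step count: 4.
Longest linear sequence: 4 steps (1 → 2 → 5 → 6 → 9); piceatannol 7 enters in step 4.

**Three steps most likely to fail**

Step 2. The ring A oxygens make the C4 carbonyl a vinylogous ester, so enamine formation may be slow. The enamine could also open the pyran ring by retro-oxa-Michael and erode C2. The fallback puts the C3 oxygen in through an alkene instead of through the ketone α-position. It sets out from 2: NaBH4 (THF–EtOH, −10 °C) gives the 2,4-cis (2S,4S)-flavan-4-ol diacetate F1. Catalytic p-TsOH in toluene at 60 °C dehydrates it to the (2S)-flav-3-ene diacetate F2. OsO4 (cat.)/NMO in acetone–H2O adds to the face away from the C2 aryl and gives the 2,3-trans-3,4-cis diol diacetate F3. K2CO3 in MeOH at 0 °C under argon frees the phenols to give the 3,4-cis tetraol F4, the C4 epimer of 6. F4 is used in step 4 in place of 6 and comes back to the route at quinone methide 8.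

Step 4. The diol can self-condense. Piceatannol can also react at C4 (between the two OH groups) or at the alkene, and some 3,4-cis product can form.

Step 3. The aluminium phenoxide para to C4 can expel the C4 oxygen and be reduced further to the 4-deoxy flavan. The free, acid-sensitive tetraol is also hard to recover from aluminium salts. The fallback separates reduction from deacylation. It sets out from 5: NaBH4 in THF–EtOH at −10 °C reduces only the ketone to the (2R,3S,4R)-7-acetoxy-2-(4-acetoxyphenyl)-4-hydroxychroman-3-yl benzoate F5. K2CO3 in MeOH at 0 °C under argon then removes the three acyl groups by transesterification and returns to 6.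

**Further compounds**
F1 | step 2 | (2S,4S)-7-acetoxy-2-(4-acetoxyphenyl)chroman-4-ol (2,4-cis) | O[C@H]1C[C@@H](c2ccc(OC(C)=O)cc2)Oc2cc(OC(C)=O)ccc12
F2 | step 2 | (2S)-7-acetoxy-2-(4-acetoxyphenyl)-2H-chromene | C1=C[C@@H](c2ccc(OC(C)=O)cc2)Oc2cc(OC(C)=O)ccc12
F3 | step 2 | (2R,3S,4S)-7-acetoxy-2-(4-acetoxyphenyl)chromane-3,4-diol (2,3-trans-3,4-cis) | O[C@@H]1[C@H](O)[C@@H](c2ccc(OC(C)=O)cc2)Oc2cc(OC(C)=O)ccc12
F4 | step 2 | (2R,3S,4S)-2-(4-hydroxyphenyl)chromane-3,4,7-triol (2,3-trans-3,4-cis) | O[C@@H]1[C@H](O)[C@@H](c2ccc(O)cc2)Oc2cc(O)ccc12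
F5 | step 3 | (2R,3S,4R)-7-acetoxy-2-(4-acetoxyphenyl)-4-hydroxychroman-3-yl benzoate | O[C@H]1[C@H](OC(=O)c2ccccc2)[C@@H](c2ccc(OC(C)=O)cc2)Oc2cc(OC(C)=O)ccc12
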